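## Analysis of the target

CNP0342712.1 is a 1,2-dioxane-3-acetic acid. The ring is O1–O2–C3–C4–C5–C6; C3 carries the acetic acid arm (C2, C1), C4 a methyl, and C6 a methyl plus a 2-methyl-10-phenyldecyl chain (C7–C16, methyl on C8, phenyl on C16). There are four stereocentres: C3 (S), C4 (S), C6 (R) and C8 (R). In the ring the C3 arm and the C4 methyl are cis, the long chain on C6 lies on the same face, and the C6 methyl on the opposite face. C8 is outside the ring, insulated from C6 by the C7 methylene, so the ring cannot control it. The O1–O2 bond is the sensitive group: it does not survive low-valent metals, catalytic hydrogenation, radical reductions or hard carbanions, and the C1 carboxyl, β to O2, lets the ring open by elimination in base. The hard part is C6, a fully substituted peroxide-bearing carbon flanked by two methylenes, each leading to a methyl-bearing stereocentre. In addition, the 3,4-cis arrangement puts the arm axial, so a reversible ring closure would drift to the wrong isomer. The plan rests on C3: it carries O2 and a two-carbon arm ending in an oxidised carbon, so O2 and the C1 oxygen are 1,3-related, which is the footprint of an oxetane O–C3–C2–C1 opened at C3 by the hydroperoxide oxygen on C6.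

## Retrosynthetic reasoning

**36 to 34.** The C1 carboxyl is taken back to the primary alcohol of 34. A carbonyl at C1 is kept out of the ring-forming step because it would acidify C2–H and let the C3–O2 bond leave by elimination. Forward, only a non-basic oxidation is needed.

**34 to 33.** The O2–C3 bond is cut. In 33, C3 is a secondary oxetane carbon that the terminal hydroperoxide oxygen can reach only from the back, through a six-membered transition state. Cutting O1–C6 instead would place the substitution on the fully substituted carbon. The ring, the C3 configuration and the free C1 oxygen all come from one isomerisation. Forward, C3 in 33 must be (R), opposite to the target and anti to the C4 methyl.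

**33 to 32, 31 and 30.** The hydroperoxide is masked as the peroxyketal 32 for the basic steps. The oxetane C1–O bond is cut to the monotosylate 31 and the 1,3-diol 30. Closing from the primary end leaves the C3–O bond untouched, so the C3 configuration is carried into 33 unchanged.

**30 to 28 and 27.** The C2–C3 bond is cut: C2 and C1 arrive as an allyl group (28) whose terminal carbon is later removed oxidatively. Reagent-controlled addition to aldehyde 27 is the one place where C3 is set, in the anti sense that the later inversion requires.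

**27 to 26, 25 and 23.** The C4–CH3 bond is cut. With the oxazolidinone 18 on C3 (imide 23), the methyl enters on one enolate face; the auxiliary is then removed reductively (26) and the alcohol oxidised (27). Bringing the methyl in on the olefination reagent would leave C4 to an unselective alkene reduction.

**23 to 22, then to 17 and 21.** The C4–C5 bond is cut as an alkene. C5 has to arrive as a carbonyl carbon attached to C6 (next paragraph), so C4 and C3 are added by olefination with phosphonate 21 (made from 18 via 20). The alkene is then saturated without touching the O–O bond.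

**17 to 16, 15, 14, 13 and 12.** The C6–O1 bond is traced to a trisubstituted epoxide spanning C5 and C6. Opening at the tertiary carbon with inversion gives the hydroperoxide 14 and leaves the epoxide oxygen on C5. With the primary oxygen of the former allylic alcohol this is a 1,2-diol (16), and glycol cleavage deletes the extra carbon to leave C5 as aldehyde 17. C6 cannot be set from its neighbours, but an epoxide of defined configuration turns the problem into a stereospecific substitution. The primary hydroxyl is silylated (13) before the opening and the hydroperoxide is capped (15) before the silyl group is removed, so the diol appears only once the peroxide is protected.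

**12 to 11 and 8.** The epoxide comes from the E-allylic alcohol 11 by reagent-controlled epoxidation. In 11 the C6–CH3 and C5–CH2OH bonds are cut back to the terminal alkyne 8: syn carbometalation puts the methyl on C6 and a one-carbon electrophile on C5 with defined geometry.

**8 to 6 and 7 (from 2, from 1); 6 to 4 and 3.** The C11–C12 bond is cut as an alkene between ynal 6 and ylide 7; its geometry is irrelevant because it is saturated together with C4=C5. Ynal 6 comes from enyne 4 by cleavage of the trisubstituted alkene, and 4 from (R)-citronellal 3 by one-carbon homologation. Citronellal supplies C6–C11 and the C8 stereocentre, which is β to every reacting centre and never at risk.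

## Alternatives that were turned down

Alternative 1: two-directional alkylation of a dithiane.
- **Disconnection and key step.** C5–C6 and C6–C7 are both cut and C6 is treated as a masked ketone. 1,3-Dithiane A3 is lithiated and alkylated twice with the same iodide A2 to give the C2-symmetric dithiane A1, with C4 and C8 in place.
- **For it.** C3–C9 is assembled in two operations from one small chiral building block, both methyl-bearing centres are bought, and no peroxide is present until late. On skeleton step economy and on C4 it is stronger than the chosen route, which needs an auxiliary-controlled methylation next to a peroxide.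
- **Against it.** The symmetry that makes it short is what the target lacks at C6. After dithiane removal, C6 is a ketone whose two arms differ only beyond C3 and C9, so the methyl or peroxide oxygen would be added without facial bias. The two identical ends must be told apart by a statistical mono-deprotection, and neither C3 nor the ring is addressed.
- **Comparison.** The chosen strategy gives up the short skeleton synthesis and in return fixes C6 by a stereospecific epoxide opening and C3 by a stereospecific displacement.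

Alternative 2: hydroperoxide opening of a tertiary epoxide.
- **Disconnection and key step.** O1–C6 is cut. Under mild acid the C3 hydroperoxide of A5 attacks the oxirane carbon C6 from the back, closing the ring 6-exo and leaving C7 as the hydroxymethyl group of A4.
- **For it.** The ring, C3, C4 and C6 are all present in A4, opening at the more substituted epoxide carbon is favoured over the seven-membered alternative, and the tail is attached last, which would suit analogues. As a ring-forming step it is as well founded as the chosen one.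
- **Against it.** The substitution is at a fully substituted carbon, where acid can ionise the epoxide before the hydroperoxide arrives, so C6 is exposed in the ring-closing step itself. The nucleophile is a secondary hydroperoxide, open to Kornblum–DeLaMare fragmentation in base. Most seriously, the C7–C8 bond and the C8 stereocentre must then be built next to quaternary C6 on a finished peroxide, by an olefination and reduction that cannot control C8 or by another auxiliary sequence.
- **Comparison.** The chosen route puts the displacement at a secondary carbon that cannot ionise, takes C8 from citronellal at the outset, and confines peroxide-stage chemistry to the C1–C5 side.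

Alternative 3: ring-closing metathesis across a peroxide.
- **Disconnection and key step.** C4=C5 is formed. The acyclic peroxide A7, with a vinyl group on C6 and an isopropenyl group on C3, is closed with the second-generation Grubbs catalyst (H2IMes)(PCy3)Cl2Ru=CHPh to the dihydrodioxine A6.
- **For it.** Ring closure is a C=C bond formation with no stereochemical demand, C3 and C6 are fixed beforehand, and dialkyl peroxides tolerate ruthenium carbenes. As a ring-forming event it is probably the most robust of the four.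
- **Against it.** A7 is an unsymmetrical peroxide between a tertiary allylic and a secondary allylic carbon; making its O–C3 bond by displacement invites elimination and SN2′ attack. The metathesis must join a 1,1-disubstituted olefin to a vinyl group on a quaternary carbon, a slow pairing. Above all, C4 is still missing: it would be created last by diimide reduction of a trisubstituted ring alkene, which is sluggish and must deliver hydrogen anti to the C3 arm while a pseudo-axial C6 substituent also shields one face.
- **Comparison.** The chosen strategy has C4 in place before ring closure and closes the ring by a displacement whose outcome is fixed by mechanism.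

Key step: step 24

Remark on the chemistry: atom numbers C1–C16, O1 and O2 of the target are used for all intermediates; the C11=C12 alkene from step 4 is drawn Z, but either isomer serves because it is saturated in step 15; commercial (R)-citronellal is assumed to be of high enantiomeric purity.

## Route

Step 1
Reactants: 1 (5-bromopentyl)benzene
Product: 2 (5-phenylpentyl)triphenylphosphonium bromide
Conditions: PPh3, MeCN, reflux
Reagents that add atoms: triphenylphosphine, c1ccccc1P(c1ccccc1)c1ccccc1
Why: SN2 quaternisation of a primary bromide by a phosphine (phosphonium salt formation for a Wittig reaction); no stereochemistry is involved.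

Step 2
Reactants: 3 (R)-citronellal
Product: 4 (4R)-4,8-dimethylnon-7-en-1-yne
Conditions: dimethyl (1-diazo-2-oxopropyl)phosphonate, K2CO3, MeOH, 0 °C → rt
Reagents that add atoms: dimethyl (1-diazo-2-oxopropyl)phosphonate, CC(=O)C(=[N+]=[N-])P(=O)(OC)OC
Why: Ohira–Bestmann (Seyferth–Gilbert) homologation of the aldehyde to the terminal alkyne under mild carbonate conditions; the stereocentre is β to the carbonyl and is not touched.

Step 3
Reactants: 4 (4R)-4,8-dimethylnon-7-en-1-yne
Product: 6 (4R)-4-methylhept-6-ynal, via ozonide 5 (not isolated)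
Conditions: O3, CH2Cl2, −78 °C (Sudan Red 7B end point); PPh3, −78 °C → rt
Reagents that add atoms: ozone, [O-][O+]=O
Why: Ozonolysis with reductive work-up; the electron-rich trisubstituted alkene reacts far faster than the terminal alkyne, and the indicator limits ozone to one equivalent.

Step 4
Reactants: 2 (5-phenylpentyl)triphenylphosphonium bromide; 6 (4R)-4-methylhept-6-ynal
Product: 8 (4R,7Z)-4-methyl-12-phenyldodec-7-en-1-yne, via ylide 7 (not isolated)
Conditions: NaN(SiMe3)2, THF, −78 → 0 °C; then 6, −78 °C → rt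
Reagents that add atoms: none
Why: Wittig olefination with a non-stabilised ylide joins C11 and C12; the ylide is not basic enough to be consumed by the alkyne C–H, and the alkene geometry is irrelevant because the bond is saturated in step 15.

Step 5
Reactants: 8 (4R,7Z)-4-methyl-12-phenyldodec-7-en-1-yne
Product: 11 (2E,5R,8Z)-3,5-dimethyl-13-phenyltrideca-2,8-dien-1-ol, via alkenylalane 9 (not isolated), via lithium alanate 10 (not isolated)
Conditions: AlMe3, Cp2ZrCl2 (25 mol %), CH2Cl2, 0 °C → rt; evaporate; n-BuLi, THF/hexane, −78 → 0 °C; (CH2O)n, rt; aq. HCl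
Reagents that add atoms: trimethylaluminium, C[Al](C)C; paraformaldehyde (as formaldehyde), C=O
Why: Zirconium-catalysed Negishi carboalumination adds CH3 and Al syn across the alkyne with CH3 on the internal carbon; the alkenylalanate then captures formaldehyde with retention of geometry, giving the E-trisubstituted allylic alcohol. The internal alkene is inert.

Step 6
Reactants: 11 (2E,5R,8Z)-3,5-dimethyl-13-phenyltrideca-2,8-dien-1-ol
Product: 12 [(2S,3S)-3-methyl-3-[(2R,5Z)-2-methyl-10-phenyldec-5-en-1-yl]oxiran-2-yl]methanol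
Conditions: Ti(OiPr)4 (10 mol %), L-(+)-diethyl tartrate (12 mol %), t-BuOOH, 4 Å MS, CH2Cl2, −20 °C
Reagents that add atoms: tert-butyl hydroperoxide, CC(C)(C)OO
Why: Sharpless asymmetric epoxidation; with L-(+)-tartrate an E-3-methylalk-2-en-1-ol should give the (2S,3S)-epoxide (the geraniol case), so C6 is set by the reagent, independently of remote C8. The isolated alkene is not epoxidised.

Step 7
Reactants: 12 [(2S,3S)-3-methyl-3-[(2R,5Z)-2-methyl-10-phenyldec-5-en-1-yl]oxiran-2-yl]methanol
Product: 13 tert-butyl{[(2S,3S)-3-methyl-3-[(2R,5Z)-2-methyl-10-phenyldec-5-en-1-yl]oxiran-2-yl]methoxy}diphenylsilane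
Conditions: TBDPSCl, imidazole, CH2Cl2, 0 °C → rt
Reagents that add atoms: tert-butyl(chloro)diphenylsilane, CC(C)(C)[Si](Cl)(c1ccccc1)c1ccccc1
Why: Silyl ether formation; the primary hydroxyl is blocked so that after epoxide opening only the hydroperoxide and one hindered secondary hydroxyl are free.

Step 8
Reactants: 13 tert-butyl{[(2S,3S)-3-methyl-3-[(2R,5Z)-2-methyl-10-phenyldec-5-en-1-yl]oxiran-2-yl]methoxy}diphenylsilane
Product: 14 (2S,3R,5R,8Z)-1-[(tert-butyldiphenylsilyl)oxy]-3-hydroperoxy-3,5-dimethyl-13-phenyltridec-8-en-2-ol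
Conditions: H2O2 (anhydrous, ca. 2 M in Et2O, large excess), H3PMo12O40 (2 mol %), Et2O, 0 °C → rt
Reagents that add atoms: hydrogen peroxide, OO
Why: Acid-catalysed perhydrolysis of a trisubstituted epoxide: H2O2 attacks the tertiary carbon C6 from the back (C5 is deactivated by the silyloxymethyl group), so C6 is inverted and the epoxide oxygen stays on C5. The large excess of nucleophile is meant to keep the opening bimolecular; the isolated cis-alkene should be inert at this temperature.

Step 9
Reactants: 14 (2S,3R,5R,8Z)-1-[(tert-butyldiphenylsilyl)oxy]-3-hydroperoxy-3,5-dimethyl-13-phenyltridec-8-en-2-ol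
Product: 15 (2S,3R,5R,8Z)-1-[(tert-butyldiphenylsilyl)oxy]-3-[(2-methoxypropan-2-yl)peroxy]-3,5-dimethyl-13-phenyltridec-8-en-2-ol
Conditions: 2-methoxypropene (1.5 equiv), PPTS (5 mol %), CH2Cl2, −20 → 0 °C; Et3N quench
Reagents that add atoms: 2-methoxypropene, COC(C)=C
Why: Peroxyketal formation by acid-catalysed addition of the hydroperoxide to an enol ether; the hydroperoxide is the more reactive and far less hindered nucleophile. The neopentyl-type C5 hydroxyl should stay free with a weak acid, low temperature and short time, which also avoids closure to a 1,2,4-trioxane.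

Step 10
Reactants: 15 (2S,3R,5R,8Z)-1-[(tert-butyldiphenylsilyl)oxy]-3-[(2-methoxypropan-2-yl)peroxy]-3,5-dimethyl-13-phenyltridec-8-en-2-ol
Product: 16 (2S,3R,5R,8Z)-3-[(2-methoxypropan-2-yl)peroxy]-3,5-dimethyl-13-phenyltridec-8-ene-1,2-diol
Conditions: Bu4NF, AcOH (1:1), THF, 0 °C → rt
Reagents that add atoms: none
Why: Fluoride-mediated desilylation, buffered with acetic acid so that no free β-peroxy alkoxide (prone to fragmentation) is generated; the peroxyketal is stable to fluoride.

Step 11
Reactants: 16 (2S,3R,5R,8Z)-3-[(2-methoxypropan-2-yl)peroxy]-3,5-dimethyl-13-phenyltridec-8-ene-1,2-diol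
Product: 17 (2R,4R,7Z)-2-[(2-methoxypropan-2-yl)peroxy]-2,4-dimethyl-12-phenyldodec-7-enal
Conditions: NaIO4, THF/pH 7 buffer, 0 °C → rt
Reagents that add atoms: none
Why: Periodate glycol cleavage removes the former carbinol carbon and turns C5 into the aldehyde; C6 is quaternary, so the α-peroxy aldehyde can neither enolise nor undergo Kornblum–DeLaMare fragmentation.

Step 12
Reactants: 18 (S)-4-benzyloxazolidin-2-one
Product: 20 (S)-4-benzyl-3-(2-bromoacetyl)oxazolidin-2-one, via lithium amide 19 (not isolated)
Conditions: n-BuLi, THF, −78 °C; BrCH2COBr, −78 → 0 °C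
Reagents that add atoms: bromoacetyl bromide, BrCC(Br)=O
Why: N-Acylation of the lithiated oxazolidinone with an acid bromide; the ring stereocentre is not involved.

Step 13
Reactants: 20 (S)-4-benzyl-3-(2-bromoacetyl)oxazolidin-2-one
Product: 21 diethyl {2-[(4S)-4-benzyl-2-oxo-1,3-oxazolidin-3-yl]-2-oxoethyl}phosphonate
Conditions: P(OEt)3, toluene, 100 °C
Reagents that add atoms: triethyl phosphite, CCOP(OCC)OCC
Why: Michaelis–Arbuzov reaction of the α-bromo imide with a trialkyl phosphite.

Step 14
Reactants: 17 (2R,4R,7Z)-2-[(2-methoxypropan-2-yl)peroxy]-2,4-dimethyl-12-phenyldodec-7-enal; 21 diethyl {2-[(4S)-4-benzyl-2-oxo-1,3-oxazolidin-3-yl]-2-oxoethyl}phosphonate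
Product: 22 (4S)-4-benzyl-3-[(2E,4R,6R,9Z)-4-[(2-methoxypropan-2-yl)peroxy]-4,6-dimethyl-14-phenyltetradeca-2,9-dienoyl]oxazolidin-2-one
Conditions: LiCl, i-Pr2NEt, MeCN, 0 °C → rt
Reagents that add atoms: none
Why: Horner–Wadsworth–Emmons olefination under Masamune–Roush conditions forms C4=C5 as the E-alkene; the mild amine base does not touch the peroxyketal and the aldehyde has no α-hydrogen.

Step 15
Reactants: 22 (4S)-4-benzyl-3-[(2E,4R,6R,9Z)-4-[(2-methoxypropan-2-yl)peroxy]-4,6-dimethyl-14-phenyltetradeca-2,9-dienoyl]oxazolidin-2-one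
Product: 23 (4S)-4-benzyl-3-[(4S,6R)-4-[(2-methoxypropan-2-yl)peroxy]-4,6-dimethyl-14-phenyltetradecanoyl]oxazolidin-2-one
Conditions: 2-nitrobenzenesulfonohydrazide (large excess, in portions), Et3N, CH2Cl2, rt
Reagents that add atoms: none
Why: Diimide reduction saturates both C4=C5 and C11=C12 by concerted syn transfer of H2 and, unlike catalytic hydrogenation, does not cleave O–O bonds. The descriptor at the peroxide carbon changes from R to S only because the CIP priorities change; the configuration is unchanged.

Step 16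
Reactants: 23 (4S)-4-benzyl-3-[(4S,6R)-4-[(2-methoxypropan-2-yl)peroxy]-4,6-dimethyl-14-phenyltetradecanoyl]oxazolidin-2-one
Product: 25 (4S)-4-benzyl-3-[(2S,4R,6R)-4-[(2-methoxypropan-2-yl)peroxy]-2,4,6-trimethyl-14-phenyltetradecanoyl]oxazolidin-2-one, via sodium enolate 24 (not isolated)
Conditions: NaN(SiMe3)2, THF, −78 °C; MeI (5 equiv), −78 °C; AcOH quench at −78 °C
Reagents that add atoms: iodomethane, CI
Why: Evans asymmetric alkylation: the chelated Z-sodium enolate is methylated on the face opposite the benzyl group, which with the (S)-auxiliary and the chain already on the enolate gives (S) at C4. The enolate is kept at −78 °C with excess MeI so that bimolecular methylation outruns the slow four-membered attack of the enolate carbon on the peroxide oxygen.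

Step 17
Reactants: 25 (4S)-4-benzyl-3-[(2S,4R,6R)-4-[(2-methoxypropan-2-yl)peroxy]-2,4,6-trimethyl-14-phenyltetradecanoyl]oxazolidin-2-one
Product: 26 (2S,4R,6R)-4-[(2-methoxypropan-2-yl)peroxy]-2,4,6-trimethyl-14-phenyltetradecan-1-ol
Conditions: LiBH4, MeOH (1 equiv), Et2O, 0 °C; aq. NaOH work-up
Reagents that add atoms: none
Why: Reductive cleavage of the N-acyl oxazolidinone to the primary alcohol; borohydride is not expected to reduce a dialkyl peroxide at 0 °C, and the auxiliary is recovered.

Step 18
Reactants: 26 (2S,4R,6R)-4-[(2-methoxypropan-2-yl)peroxy]-2,4,6-trimethyl-14-phenyltetradecan-1-ol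
Product: 27 (2S,4R,6R)-4-[(2-methoxypropan-2-yl)peroxy]-2,4,6-trimethyl-14-phenyltetradecanal
Conditions: Dess–Martin periodinane, NaHCO3, CH2Cl2, 0 °C → rt
Reagents that add atoms: none
Why: Dess–Martin oxidation to the α-methyl aldehyde under buffered, non-epimerising conditions; the aldehyde is used at once.

Step 19
Reactants: 27 (2S,4R,6R)-4-[(2-methoxypropan-2-yl)peroxy]-2,4,6-trimethyl-14-phenyltetradecanal
Product: 28 (4R,5S,7R,9R)-7-[(2-methoxypropan-2-yl)peroxy]-5,7,9-trimethyl-17-phenylheptadec-1-en-4-ol
Conditions: (+)-B-methoxydiisopinocampheylborane [(+)-Ipc2BOMe, (−)-α-pinene series], allylMgBr, Et2O, −78 °C → rt; then 27, −78 °C; NaOH, H2O2, rt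
Reagents that add atoms: allylmagnesium bromide, C=CC[Mg]Br
Why: Brown asymmetric allylboration: the B-allyldiisopinocampheylborane of the (−)-α-pinene series should deliver allyl to the Re face of the aldehyde through a chair transition state, giving the (3R) carbinol (target numbering), anti to the C4 methyl. Reagent control is expected to override the weak Felkin–Anh preference of the α-methyl aldehyde.

Step 20
Reactants: 28 (4R,5S,7R,9R)-7-[(2-methoxypropan-2-yl)peroxy]-5,7,9-trimethyl-17-phenylheptadec-1-en-4-ol
Product: 30 (3R,4S,6R,8R)-6-[(2-methoxypropan-2-yl)peroxy]-4,6,8-trimethyl-16-phenylhexadecane-1,3-diol, via ozonide 29 (not isolated)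
Conditions: O3, CH2Cl2, −78 °C; then NaBH4, MeOH, −78 °C → rt
Reagents that add atoms: ozone, [O-][O+]=O
Why: Ozonolysis of the terminal alkene with borohydride work-up gives the C1 primary alcohol directly; the peroxyketal, the carbinol and the phenyl ring are inert at −78 °C.

Step 21
Reactants: 30 (3R,4S,6R,8R)-6-[(2-methoxypropan-2-yl)peroxy]-4,6,8-trimethyl-16-phenylhexadecane-1,3-diol
Product: 31 (3R,4S,6R,8R)-3-hydroxy-6-[(2-methoxypropan-2-yl)peroxy]-4,6,8-trimethyl-16-phenylhexadecyl 4-methylbenzenesulfonate
Conditions: TsCl (1.05 equiv), Et3N, Me3N·HCl (cat.), CH2Cl2, 0 °C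
Reagents that add atoms: 4-methylbenzenesulfonyl chloride, Cc1ccc(cc1)S(Cl)(=O)=O
Why: Selective sulfonylation of the primary hydroxyl of a 1,3-diol, differentiated sterically from the β-branched secondary hydroxyl.

Step 22
Reactants: 31 (3R,4S,6R,8R)-3-hydroxy-6-[(2-methoxypropan-2-yl)peroxy]-4,6,8-trimethyl-16-phenylhexadecyl 4-methylbenzenesulfonate
Product: 32 (2R)-2-[(2S,4R,6R)-4-[(2-methoxypropan-2-yl)peroxy]-4,6-dimethyl-14-phenyltetradecan-2-yl]oxetane
Conditions: KOt-Bu, THF, 0 °C → rt
Reagents that add atoms: none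
Why: Intramolecular Williamson etherification (4-exo-tet) of the C3 alkoxide on the primary tosylate closes the oxetane with retention at C3; the peroxyketal has no hydrogen on either peroxide-bearing carbon and is stable to alkoxide.

Step 23
Reactants: 32 (2R)-2-[(2S,4R,6R)-4-[(2-methoxypropan-2-yl)peroxy]-4,6-dimethyl-14-phenyltetradecan-2-yl]oxetane
Product: 33 (2R)-2-[(2S,4R,6R)-4-hydroperoxy-4,6-dimethyl-14-phenyltetradecan-2-yl]oxetane
Conditions: AcOH/THF/H2O (4:2:1), rt
Reagents that add atoms: none
Why: Mild acid hydrolysis of the peroxyketal (acetal-type cleavage) releases the tertiary hydroperoxide; a 2-alkyloxetane should be stable to dilute acetic acid at room temperature.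

Step 24
Reactants: 33 (2R)-2-[(2S,4R,6R)-4-hydroperoxy-4,6-dimethyl-14-phenyltetradecan-2-yl]oxetane
Product: 34 2-[(3S,4S,6R)-4,6-dimethyl-6-[(2R)-2-methyl-10-phenyldecyl]-1,2-dioxan-3-yl]ethan-1-ol
Conditions: Me3SiOTf (20 mol %), CH2Cl2 (0.01 M), −78 → −30 °C; aq. NaHCO3
Reagents that add atoms: none
Why: Lewis acid-promoted intramolecular opening of an oxetane by a hydroperoxide, a known route to 1,2-dioxanes. The silyl triflate (or the triflic acid it releases) activates the oxetane oxygen; the terminal hydroperoxide oxygen then attacks C3 anti to the departing C3–O bond, forming O2–C3 while the oxetane oxygen stays on C1 as the primary alcohol after work-up. The ring closes 6-exo-tet (O2, O1, C6, C5, C4 and C3 in the ring, the breaking bond outside it); attack at C1 would need an eight-membered transition state and is not expected. The only new stereocentre, C3, is fixed by mechanism: backside displacement inverts the (R)-carbinol carbon set in step 19 to (S), giving the 3,4-cis relationship that a reversible closure would not favour. C3 is secondary and has no cation-stabilising group, so ionisation is not expected; C4, C6 and C8 are untouched. High dilution should let intramolecular opening outrun intermolecular opening, and low temperature with substoichiometric Lewis acid is meant to spare the tertiary hydroperoxide from acid-induced rearrangement. Release of oxetane ring strain drives the reaction.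

Step 25
Reactants: 34 2-[(3S,4S,6R)-4,6-dimethyl-6-[(2R)-2-methyl-10-phenyldecyl]-1,2-dioxan-3-yl]ethan-1-ol
Product: 36 2-[(3S,4S,6R)-4,6-dimethyl-6-[(2R)-2-methyl-10-phenyldecyl]-1,2-dioxan-3-yl]acetic acid, via aldehyde 35 (not isolated)
Conditions: TEMPO (20 mol %), PhI(OAc)2 (2.5 equiv), MeCN/pH 7 buffer (1:1), 0 °C → rt
Reagents that add atoms: water, O
Why: TEMPO-catalysed oxidation with a hypervalent iodine co-oxidant takes the primary alcohol through the aldehyde hydrate to the acid under near-neutral conditions; base, which would open the β-peroxy carbonyl system by elimination, is avoided and the O–O bond is inert to these oxidants.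

## Compound list

1 | (5-bromopentyl)benzene | BrCCCCCc1ccccc1 | starting material
2 | (5-phenylpentyl)triphenylphosphonium bromide | [Br-].c1ccccc1CCCCC[P+](c1ccccc1)(c1ccccc1)c1ccccc1 | intermediate
3 | (R)-citronellal, (3R)-3,7-dimethyloct-6-enal | C[C@H](CCC=C(C)C)CC=O | starting material
4 | (4R)-4,8-dimethylnon-7-en-1-yne | C[C@H](CCC=C(C)C)CC#C | intermediate
5 | 3,3-dimethyl-5-[(3R)-3-methylhex-5-yn-1-yl]-1,2,4-trioxolane (secondary ozonide of 4) | C[C@H](CCC1OOC(C)(C)O1)CC#C | intermediate
6 | (4R)-4-methylhept-6-ynal | C[C@H](CCC=O)CC#C | intermediate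
7 | (5-phenylpentylidene)triphenylphosphorane | c1ccccc1CCCCC=P(c1ccccc1)(c1ccccc1)c1ccccc1 | intermediate
8 | (4R,7Z)-4-methyl-12-phenyldodec-7-en-1-yne | C[C@H](CC/C=C\CCCCc1ccccc1)CC#C | intermediate
9 | dimethyl[(1E,4R,7Z)-2,4-dimethyl-12-phenyldodeca-1,7-dien-1-yl]alane | C[Al](C)/C=C(\C)C[C@H](C)CC/C=C\CCCCc1ccccc1 | intermediate
10 | lithium butyl(dimethyl)[(1E,4R,7Z)-2,4-dimethyl-12-phenyldodeca-1,7-dien-1-yl]aluminate | [Li+].CCCC[Al-](C)(C)/C=C(\C)C[C@H](C)CC/C=C\CCCCc1ccccc1 | intermediate
11 | (2E,5R,8Z)-3,5-dimethyl-13-phenyltrideca-2,8-dien-1-ol | OC/C=C(\C)C[C@H](C)CC/C=C\CCCCc1ccccc1 | intermediate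
12 | [(2S,3S)-3-methyl-3-[(2R,5Z)-2-methyl-10-phenyldec-5-en-1-yl]oxiran-2-yl]methanol | OC[C@@H]1O[C@@]1(C)C[C@H](C)CC/C=C\CCCCc1ccccc1 | intermediate
13 | tert-butyl{[(2S,3S)-3-methyl-3-[(2R,5Z)-2-methyl-10-phenyldec-5-en-1-yl]oxiran-2-yl]methoxy}diphenylsilane | CC(C)(C)[Si](c1ccccc1)(c1ccccc1)OC[C@@H]1O[C@@]1(C)C[C@H](C)CC/C=C\CCCCc1ccccc1 | intermediate
14 | (2S,3R,5R,8Z)-1-[(tert-butyldiphenylsilyl)oxy]-3-hydroperoxy-3,5-dimethyl-13-phenyltridec-8-en-2-ol | CC(C)(C)[Si](c1ccccc1)(c1ccccc1)OC[C@H](O)[C@](C)(OO)C[C@H](C)CC/C=C\CCCCc1ccccc1 | intermediate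
15 | (2S,3R,5R,8Z)-1-[(tert-butyldiphenylsilyl)oxy]-3-[(2-methoxypropan-2-yl)peroxy]-3,5-dimethyl-13-phenyltridec-8-en-2-ol | CC(C)(C)[Si](c1ccccc1)(c1ccccc1)OC[C@H](O)[C@](C)(OOC(C)(C)OC)C[C@H](C)CC/C=C\CCCCc1ccccc1 | intermediate
16 | (2S,3R,5R,8Z)-3-[(2-methoxypropan-2-yl)peroxy]-3,5-dimethyl-13-phenyltridec-8-ene-1,2-diol | OC[C@H](O)[C@](C)(OOC(C)(C)OC)C[C@H](C)CC/C=C\CCCCc1ccccc1 | intermediate
17 | (2R,4R,7Z)-2-[(2-methoxypropan-2-yl)peroxy]-2,4-dimethyl-12-phenyldodec-7-enal | O=C[C@](C)(OOC(C)(C)OC)C[C@H](C)CC/C=C\CCCCc1ccccc1 | intermediate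
18 | (S)-4-benzyloxazolidin-2-one | O=C1N[C@@H](Cc2ccccc2)CO1 | starting material
19 | N-lithio-(S)-4-benzyloxazolidin-2-one | [Li]N1[C@@H](Cc2ccccc2)COC1=O | intermediate
20 | (S)-4-benzyl-3-(2-bromoacetyl)oxazolidin-2-one | O=C1N(C(=O)CBr)[C@@H](Cc2ccccc2)CO1 | intermediate
21 | diethyl {2-[(4S)-4-benzyl-2-oxo-1,3-oxazolidin-3-yl]-2-oxoethyl}phosphonate | O=C1N(C(=O)CP(=O)(OCC)OCC)[C@@H](Cc2ccccc2)CO1 | intermediate
22 | (4S)-4-benzyl-3-[(2E,4R,6R,9Z)-4-[(2-methoxypropan-2-yl)peroxy]-4,6-dimethyl-14-phenyltetradeca-2,9-dienoyl]oxazolidin-2-one | O=C1N(C(=O)/C=C/[C@](C)(OOC(C)(C)OC)C[C@H](C)CC/C=C\CCCCc2ccccc2)[C@@H](Cc2ccccc2)CO1 | intermediate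
23 | (4S)-4-benzyl-3-[(4S,6R)-4-[(2-methoxypropan-2-yl)peroxy]-4,6-dimethyl-14-phenyltetradecanoyl]oxazolidin-2-one | O=C1N(C(=O)CC[C@](C)(OOC(C)(C)OC)C[C@H](C)CCCCCCCCc2ccccc2)[C@@H](Cc2ccccc2)CO1 | intermediate
24 | sodium (Z)-enolate of imide 23 | [Na+].[O-]/C(=C\C[C@](C)(OOC(C)(C)OC)C[C@H](C)CCCCCCCCc1ccccc1)N1[C@@H](Cc2ccccc2)COC1=O | intermediate
25 | (4S)-4-benzyl-3-[(2S,4R,6R)-4-[(2-methoxypropan-2-yl)peroxy]-2,4,6-trimethyl-14-phenyltetradecanoyl]oxazolidin-2-one | O=C1N(C(=O)[C@@H](C)C[C@](C)(OOC(C)(C)OC)C[C@H](C)CCCCCCCCc2ccccc2)[C@@H](Cc2ccccc2)CO1 | intermediate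
26 | (2S,4R,6R)-4-[(2-methoxypropan-2-yl)peroxy]-2,4,6-trimethyl-14-phenyltetradecan-1-ol | OC[C@@H](C)C[C@](C)(OOC(C)(C)OC)C[C@H](C)CCCCCCCCc1ccccc1 | intermediate
27 | (2S,4R,6R)-4-[(2-methoxypropan-2-yl)peroxy]-2,4,6-trimethyl-14-phenyltetradecanal | O=C[C@@H](C)C[C@](C)(OOC(C)(C)OC)C[C@H](C)CCCCCCCCc1ccccc1 | intermediate
28 | (4R,5S,7R,9R)-7-[(2-methoxypropan-2-yl)peroxy]-5,7,9-trimethyl-17-phenylheptadec-1-en-4-ol | C=CC[C@@H](O)[C@@H](C)C[C@](C)(OOC(C)(C)OC)C[C@H](C)CCCCCCCCc1ccccc1 | intermediate
29 | (2R,3S,5R,7R)-5-[(2-methoxypropan-2-yl)peroxy]-3,5,7-trimethyl-15-phenyl-1-(1,2,4-trioxolan-3-yl)pentadecan-2-ol (secondary ozonide of 28) | O1OC(C[C@@H](O)[C@@H](C)C[C@](C)(OOC(C)(C)OC)C[C@H](C)CCCCCCCCc2ccccc2)OC1 | intermediate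
30 | (3R,4S,6R,8R)-6-[(2-methoxypropan-2-yl)peroxy]-4,6,8-trimethyl-16-phenylhexadecane-1,3-diol | OCC[C@@H](O)[C@@H](C)C[C@](C)(OOC(C)(C)OC)C[C@H](C)CCCCCCCCc1ccccc1 | intermediate
31 | (3R,4S,6R,8R)-3-hydroxy-6-[(2-methoxypropan-2-yl)peroxy]-4,6,8-trimethyl-16-phenylhexadecyl 4-methylbenzenesulfonate | Cc1ccc(cc1)S(=O)(=O)OCC[C@@H](O)[C@@H](C)C[C@](C)(OOC(C)(C)OC)C[C@H](C)CCCCCCCCc1ccccc1 | intermediate
32 | (2R)-2-[(2S,4R,6R)-4-[(2-methoxypropan-2-yl)peroxy]-4,6-dimethyl-14-phenyltetradecan-2-yl]oxetane | C[C@H](CCCCCCCCc1ccccc1)C[C@@](C)(OOC(C)(C)OC)C[C@H](C)[C@H]1CCO1 | intermediate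
33 | (2R)-2-[(2S,4R,6R)-4-hydroperoxy-4,6-dimethyl-14-phenyltetradecan-2-yl]oxetane | C[C@H](CCCCCCCCc1ccccc1)C[C@@](C)(OO)C[C@H](C)[C@H]1CCO1 | intermediate
34 | 2-[(3S,4S,6R)-4,6-dimethyl-6-[(2R)-2-methyl-10-phenyldecyl]-1,2-dioxan-3-yl]ethan-1-ol | C[C@H](CCCCCCCCc1ccccc1)C[C@]1(C)C[C@H](C)[C@H](CCO)OO1 | intermediate
35 | 2-[(3S,4S,6R)-4,6-dimethyl-6-[(2R)-2-methyl-10-phenyldecyl]-1,2-dioxan-3-yl]acetaldehyde | C[C@H](CCCCCCCCc1ccccc1)C[C@]1(C)C[C@H](C)[C@H](CC=O)OO1 | intermediate
36 | 2-[(3S,4S,6R)-4,6-dimethyl-6-[(2R)-2-methyl-10-phenyldecyl]-1,2-dioxan-3-yl]acetic acid (CNP0342712.1) | C[C@H](CCCCCCCCc1ccccc1)C[C@]1(C)C[C@H](C)[C@H](CC(=O)O)OO1 | target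

## Step count and least certain steps

Total: 25 steps. Longest linear sequence: 22 steps, from (R)-citronellal 3 (steps 2–11 and 14–25).

**Step 24 (key step).**
- *What may go wrong:* acid-induced rearrangement of the tertiary hydroperoxide (Hock-type migration and fragmentation), or intermolecular opening at the unhindered C1 of a second molecule, either of which could compete with the slower attack at the β-branched secondary C3.
- *Fallback (from 30, back at 34):* replace the oxetane by a sulfonate leaving group on C3.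
  - Diol 30 is silylated at the primary hydroxyl (TBDPSCl, imidazole) to (3R,4S,6R,8R)-1-[(tert-butyldiphenylsilyl)oxy]-6-[(2-methoxypropan-2-yl)peroxy]-4,6,8-trimethyl-16-phenylhexadecan-3-ol F1.
  - Mesylation (MsCl, Et3N) gives (3R,4S,6R,8R)-1-[(tert-butyldiphenylsilyl)oxy]-6-[(2-methoxypropan-2-yl)peroxy]-4,6,8-trimethyl-16-phenylhexadecan-3-yl methanesulfonate F2.
  - AcOH/THF/H2O hydrolyses the peroxyketal to (3R,4S,6R,8R)-1-[(tert-butyldiphenylsilyl)oxy]-6-hydroperoxy-4,6,8-trimethyl-16-phenylhexadecan-3-yl methanesulfonate F3.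
  - KOt-Bu with 18-crown-6 in THF at 0 °C (or CsOH in DMF) closes the ring by intramolecular alkylation of the hydroperoxide anion, 6-exo-tet with inversion at C3, to tert-butyl{2-[(3S,4S,6R)-4,6-dimethyl-6-[(2R)-2-methyl-10-phenyldecyl]-1,2-dioxan-3-yl]ethoxy}diphenylsilane F4.
  - Bu4NF/AcOH returns to 34. This detour also removes the oxetane closure of step 22.

**Step 16 (methylation).**
- *What may go wrong:* loss of the enolate by intramolecular displacement at the peroxide oxygen (closure of a four-membered ether with expulsion of the ketal alkoxide), or incomplete face selectivity with the small electrophile.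
- *Fallback (from 17, back at 27):* form the C4–H bond instead of the C4–C bond, with no carbanion near the peroxide. This variant has no control at C4.
  - Aldehyde 17 is olefinated with 2-(triphenylphosphoranylidene)propanal (toluene, 80 °C) to (2E,4R,6R,9Z)-4-[(2-methoxypropan-2-yl)peroxy]-2,4,6-trimethyl-14-phenyltetradeca-2,9-dienal F5.
  - Iminium-catalysed transfer hydrogenation (Hantzsch ester, dibenzylammonium trifluoroacetate cat., THF) reduces the conjugated alkene to (4R,6R,9Z)-4-[(2-methoxypropan-2-yl)peroxy]-2,4,6-trimethyl-14-phenyltetradec-9-enal F6 as both C2 epimers.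
  - Diimide, as in step 15, saturates the remaining alkene and gives 27 together with its epimer (2R,4R,6R)-4-[(2-methoxypropan-2-yl)peroxy]-2,4,6-trimethyl-14-phenyltetradecanal F7.
  - The epimers would be separated as the diastereomeric alcohols after step 19.

**Step 19 (allylation).**
- *What may go wrong:* erosion of reagent control in the mismatched addition (reagent against the Felkin–Anh preference) and partial epimerisation of the α-methyl aldehyde before it is consumed; the (3S) epimer would end as the 3,4-trans dioxane.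
- *Fallback (from 27, back at 30):* add C2 and C1 as a chiral acetate enolate instead of an allyl group.
  - (R)-2-Hydroxy-1,2,2-triphenylethyl acetate is doubly deprotonated (LiN(i-Pr)2, THF, −78 °C) and added to 27 at −100 °C to give (R)-2-hydroxy-1,2,2-triphenylethyl (3R,4S,6R,8R)-3-hydroxy-6-[(2-methoxypropan-2-yl)peroxy]-4,6,8-trimethyl-16-phenylhexadecanoate F8.
  - LiBH4 in THF reduces the ester directly to diol 30, which also makes the ozonolysis of step 20 unnecessary.

## Further compounds

F1 | step 24 | (3R,4S,6R,8R)-1-[(tert-butyldiphenylsilyl)oxy]-6-[(2-methoxypropan-2-yl)peroxy]-4,6,8-trimethyl-16-phenylhexadecan-3-ol | CC(C)(C)[Si](c1ccccc1)(c1ccccc1)OCC[C@@H](O)[C@@H](C)C[C@](C)(OOC(C)(C)OC)C[C@H](C)CCCCCCCCc1ccccc1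
F2 | step 24 | (3R,4S,6R,8R)-1-[(tert-butyldiphenylsilyl)oxy]-6-[(2-methoxypropan-2-yl)peroxy]-4,6,8-trimethyl-16-phenylhexadecan-3-yl methanesulfonate | CC(C)(C)[Si](c1ccccc1)(c1ccccc1)OCC[C@@H](OS(C)(=O)=O)[C@@H](C)C[C@](C)(OOC(C)(C)OC)C[C@H](C)CCCCCCCCc1ccccc1
F3 | step 24 | (3R,4S,6R,8R)-1-[(tert-butyldiphenylsilyl)oxy]-6-hydroperoxy-4,6,8-trimethyl-16-phenylhexadecan-3-yl methanesulfonate | CC(C)(C)[Si](c1ccccc1)(c1ccccc1)OCC[C@@H](OS(C)(=O)=O)[C@@H](C)C[C@](C)(OO)C[C@H](C)CCCCCCCCc1ccccc1
F4 | step 24 | tert-butyl{2-[(3S,4S,6R)-4,6-dimethyl-6-[(2R)-2-methyl-10-phenyldecyl]-1,2-dioxan-3-yl]ethoxy}diphenylsilane | C[C@H](CCCCCCCCc1ccccc1)C[C@]1(C)C[C@H](C)[C@H](CCO[Si](c2ccccc2)(c2ccccc2)C(C)(C)C)OO1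
F5 | step 16 | (2E,4R,6R,9Z)-4-[(2-methoxypropan-2-yl)peroxy]-2,4,6-trimethyl-14-phenyltetradeca-2,9-dienal | O=C/C(C)=C/[C@](C)(OOC(C)(C)OC)C[C@H](C)CC/C=C\CCCCc1ccccc1
F6 | step 16 | (4R,6R,9Z)-4-[(2-methoxypropan-2-yl)peroxy]-2,4,6-trimethyl-14-phenyltetradec-9-enal, both C2 epimers | O=CC(C)C[C@](C)(OOC(C)(C)OC)C[C@H](C)CC/C=C\CCCCc1ccccc1
F7 | step 16 | (2R,4R,6R)-4-[(2-methoxypropan-2-yl)peroxy]-2,4,6-trimethyl-14-phenyltetradecanal | O=C[C@H](C)C[C@](C)(OOC(C)(C)OC)C[C@H](C)CCCCCCCCc1ccccc1
F8 | step 19 | (R)-2-hydroxy-1,2,2-triphenylethyl (3R,4S,6R,8R)-3-hydroxy-6-[(2-methoxypropan-2-yl)peroxy]-4,6,8-trimethyl-16-phenylhexadecanoate | O=C(C[C@@H](O)[C@@H](C)C[C@](C)(OOC(C)(C)OC)C[C@H](C)CCCCCCCCc1ccccc1)O[C@H](c1ccccc1)C(O)(c1ccccc1)c1ccccc1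
A1 | alternative 1 | 2,2-bis[(2S)-3-[(tert-butyldimethylsilyl)oxy]-2-methylpropyl]-1,3-dithiane | CC(C)(C)[Si](C)(C)OC[C@@H](C)CC1(C[C@H](C)CO[Si](C)(C)C(C)(C)C)SCCCS1
A2 | alternative 1 | tert-butyl{[(2R)-3-iodo-2-methylpropyl]oxy}dimethylsilane | CC(C)(C)[Si](C)(C)OC[C@@H](C)CI
A3 | alternative 1 | 1,3-dithiane | C1CSCSC1
A4 | alternative 2 | {(3S,5S,6S)-6-{2-[(tert-butyldiphenylsilyl)oxy]ethyl}-3,5-dimethyl-1,2-dioxan-3-yl}methanol | OC[C@]1(C)C[C@H](C)[C@H](CCO[Si](c2ccccc2)(c2ccccc2)C(C)(C)C)OO1
A5 | alternative 2 | tert-butyl{[(3S,4S)-3-hydroperoxy-4-methyl-5-[(2R)-2-methyloxiran-2-yl]pentyl]oxy}diphenylsilane | O1C[C@@]1(C)C[C@H](C)[C@H](CCO[Si](c2ccccc2)(c2ccccc2)C(C)(C)C)OO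
A6 | alternative 3 | tert-butyl{2-[(3S,6R)-4,6-dimethyl-6-[(2R)-2-methyl-10-phenyldecyl]-3,6-dihydro-1,2-dioxin-3-yl]ethoxy}diphenylsilane | C[C@H](CCCCCCCCc1ccccc1)C[C@]1(C)C=C(C)[C@H](CCO[Si](c2ccccc2)(c2ccccc2)C(C)(C)C)OO1
A7 | alternative 3 | tert-butyl{[(3S)-3-{[(3R,5R)-3,5-dimethyl-13-phenyltridec-1-en-3-yl]peroxy}-4-methylpent-4-en-1-yl]oxy}diphenylsilane | C[C@H](CCCCCCCCc1ccccc1)C[C@](C)(C=C)OO[C@@H](CCO[Si](c1ccccc1)(c1ccccc1)C(C)(C)C)C(C)=C
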